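## The problem

Isoplagilin (21) is a biaryl of two catechol rings (ring B and ring C), each carrying a 2-(3-methoxyphenyl)ethyl arm that ends in ring A (on ring B) or ring D (on ring C). It has no stereocentre, so the task is one of regiochemistry and of the order in which five aryl–carbon bonds are made: the four aryl–CH2 bonds of two ethylene bridges and one biaryl bond. The two catechol rings are not equivalent. Ring B carries its arm at C1, hydroxyls at C3 and C4 and ring C at C5; ring C is joined through C1, carries hydroxyls at C3 and C4 and has its arm at C6, ortho to the biaryl bond. The biaryl bond is therefore flanked by an oxygen on one side and an alkyl chain on the other, so its formation is moderately hindered. The free catechols oxidise easily to ortho-quinones and bind metals, so they must stay masked until the last step, and the mask must come off without touching the two methyl ethers. Benzyl ethers meet this, but they rule out heterogeneous hydrogenation of an alkene at any intermediate stage. Any stereocentre made on the way must be removable. The feature that opens the key step is the CH2–CH2 bridge between ring A and C1 of ring B: it is a vinyl group flanked by an aryl nucleophile and an aryl electrophile, and C1 of ring B lies para to the C4 oxygen and between two C–H positions, so it can be reached as an unhindered aryl triflate from a formyl group.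

## Retrosynthesis

**Unmasking (21 ⇐ 20 ⇐ 19).** The last cut is at the four benzyl–oxygen bonds of tetra-O-benzyl isoplagilin 20. Hydrogenolysis is placed last because 21 is an air-sensitive bis-catechol, and it only has to spare the aryl methyl ethers. 20 is then traced to the benzylic boronic ester 19 by exchanging the C–H bond next to ring A for a C–B bond. This does not simplify the skeleton; it installs the retron of the key step, and a benzylic carbon is the position where a C–B bond is most easily replaced by C–H. The forward reaction must cleave the C–B bond without oxidising it.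

**First bridge (19 ⇐ 14 + 15 + 17).** Two bonds are cut together: ring A–CH and CH2–C1 of ring B. This leaves aryl triflate 14, vinylboronic ester 15 and (3-methoxyphenyl)lithium 17, the last made from 3-bromoanisole 16; 17 and 15 combine to the ate complex 18.
- The neighbouring cuts are olefination of aldehyde 11 followed by alkene reduction, and an alkyl–aryl Suzuki coupling of 14.
- Olefination of 11 would be two operations shorter. It would, however, need a second non-catalytic alkene reduction on a large stilbene, and it fixes ring A as a benzylic phosphorus reagent.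
- The alkyl-Suzuki cut needs a stoichiometric hydroboration and is kept as the fallback.
- The conjunctive cut forms both bonds in one operation from three simple pieces, brings in ring A last from an aryl bromide, and builds the bridge at the saturated level, so no alkene has to be reduced beside four benzyl ethers.
- 14 is simpler than 19 by the whole ring A arm. The forward reaction must favour the 1,2-metallate shift over direct transfer of aryl or vinyl from boron to palladium, and must tolerate the bromide that accompanies 17.

**Triflate from aldehyde (14 ⇐ 13 ⇐ 12 ⇐ 11).** The S–O bond of 14 is cut to phenol 13, and the aryl C–O bond of 13 is traced through formate 12 to the aryl–CHO bond of 11. A Baeyer–Villiger oxidation is the natural choice because the formyl carbon sits para to the C4 benzyloxy group, which directs aryl migration. The formyl group is also what makes ring B available from a commercial bromocatechol aldehyde. The price is two functional-group steps. The forward reactions must leave the second electron-rich ring and the benzylic positions unoxidised.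

**Biaryl bond (11 ⇐ 10 + 8).** The C5(ring B)–C1(ring C) bond is cut to bromoaldehyde 10 and arylboronic ester 8. Placing the halide on the formyl-bearing ring gives the easier oxidative addition, and placing boron on ring C lets the arm be finished before the coupling. Each partner has one ortho substituent, so a Suzuki–Miyaura coupling with a bulky phosphine is sufficient. The cut divides the molecule into two pieces of similar size.

**Second bridge (8 ⇐ 7 ⇐ 6 ⇐ 5 ⇐ 2 + 3, through 4).** The C–B bond of 8 is traced through aryllithium 7 to the C–Br bond of 6. The bridge of 6 is cut at its central bond after adding unsaturation (stilbene 5), which leads to bromoaldehyde 2 and phosphonium salt 3 (ylide 4). Here the classical olefination is preferred over a second conjunctive coupling: the arm is ortho to the future biaryl bond, and the formyl group that becomes the arm is also the group that directs the bromine to the correct carbon. The alkene reduction must spare the aryl bromide and the benzyl ethers.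

**Starting materials (2 ⇐ 1; 10 ⇐ 9).** 2 comes from 3,4-bis(benzyloxy)benzaldehyde 1 by cutting the C–Br bond; electrophilic bromination of 1 goes to the position ortho to the formyl group. 10 comes from 3-bromo-4,5-dihydroxybenzaldehyde 9 by cutting two O–benzyl bonds. Both catechol patterns are bought, not built.

## Roads not taken

**Alternative 1:** The cut is the biaryl bond, made intramolecularly through an ester tether. The aryl 2-bromobenzoate A2, assembled from a ring B phenol and a ring C acid, would undergo palladium-catalysed C–H arylation to the benzochromenone lactone A1.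
- Merits: the ring closure is six-membered and intramolecular, which removes the steric concern of an intermolecular biaryl coupling. The site of arylation on ring B is fixed because the other ortho position carries the methoxymethyl ether. No boron reagent is needed.
- Weak points: the lactone carbonyl carbon of A1 sits where the ring C arm must grow. It would have to be reduced, the released ring B phenol re-protected, the carbon oxidised back to the aldehyde level, olefinated and the alkene reduced. Three kinds of phenol protection would be in play, and aryl esters are prone to acyl C–O cleavage under hot carbonate conditions.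
- Comparison: this road forms the biaryl bond more reliably than step 6. The chosen plan sets against that a biaryl with only one ortho substituent per ring, which is within normal Suzuki scope, and two arms that need no redox correction after the coupling.

**Alternative 2:** The cut is at two C–O bonds, C3–O of ring B and C4–O of ring C, made last. The bis-phenol A4 would be oxidised at both rings by 2-iodoxybenzoic acid A5 to the bis(ortho-quinone) A3 and reduced in the same flask to 21.
- Merits: this is the shortest end game and the best protecting-group economy. Only one oxygen per ring is carried, there is no final hydrogenolysis, and the bridge chemistry of the chosen plan could be used unchanged on the way to A4.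
- Weak points: the ring C phenol of A4 has two free ortho positions, C2 and C4; C2 is hindered by the biaryl bond but not blocked. A3 is a doubly electrophilic intermediate placed beside two electron-rich anisole rings and four benzylic CH2 groups. Two oxidations on one molecule multiply every loss, and the least controllable step falls on the most valuable material.
- Comparison: in step count and atom economy this road is better. The chosen plan sets against it that both catechol patterns are fixed from the start in 1 and 9, and that its last step is a clean hydrogenolysis.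

**Alternative 3:** The cut is at the C2–C3 and C4–C5 bonds of ring C, which would be built by cycloaddition. The 2-aryl-3-phenethylbuta-1,3-diene A7 would react with vinylene carbonate A8 in a thermal Diels–Alder reaction to give the cis-fused cyclohexene carbonate A6. Carbonate hydrolysis and a double oxidation with aromatisation would then give the catechol.
- Merits: the dienophile is symmetric, so there is no regiochemical question, and the two ring C oxygens arrive exactly at C3 and C4. No biaryl cross-coupling is needed, because the ring B–ring C bond is already present in A7.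
- Weak points: A7 is a 2,3-disubstituted butadiene carrying all of ring B, so it needs several steps of its own. A8 is a sluggish dienophile that needs high temperature, where a 2-aryl diene can dimerise or polymerise. Two stereocentres are made only to be destroyed, and the aromatisation must be done beside benzyl ethers and benzylic CH2 groups.
- Comparison: the road would be attractive if the ring C oxygenation pattern were hard to buy. Because 1 supplies it, building ring C from scratch costs steps that the chosen plan does not need. The chosen plan in turn has to accept a cross-coupling at a moderately hindered biaryl bond.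

Key step: step 9

## Route

Remark on the chemistry: (3-methoxybenzyl)triphenylphosphonium chloride (3) is taken as a purchasable salt. The aryllithium 17 is made in the flask from 3-bromoanisole (16), so the bromide formed there is removed with NaOTf in the key step. The boron-bearing carbon of 19 is formed racemic and is written without configuration.

Step 1
Reactants: 1 3,4-bis(benzyloxy)benzaldehyde
Product: 2 4,5-bis(benzyloxy)-2-bromobenzaldehyde
Conditions: Br2, NaOAc, AcOH, rt
Reagents that add atoms: bromine, BrBr
Why: Electrophilic aromatic bromination; the position para to the 3-benzyloxy group and ortho to the formyl group is the most activated free site, as in other 3,4-dialkoxybenzaldehydes, and NaOAc buffers the HBr so the benzyl ethers are not cleaved.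

Step 2
Reactants: 2 4,5-bis(benzyloxy)-2-bromobenzaldehyde; 3 (3-methoxybenzyl)triphenylphosphonium chloride
Product: 5 1,2-bis(benzyloxy)-4-bromo-5-[2-(3-methoxyphenyl)ethenyl]benzene (E/Z mixture), via phosphonium ylide 4 (not isolated)
Conditions: 3, KOtBu, THF, 0 °C; then 2, 0 °C to rt
Reagents that add atoms: none
Why: Wittig olefination of an aromatic aldehyde with a semi-stabilised benzylic ylide; the E/Z mixture does not matter because both isomers give 6 in step 3, and the aryl bromide and benzyl ethers are inert to the ylide.

Step 3
Reactants: 5 1,2-bis(benzyloxy)-4-bromo-5-[2-(3-methoxyphenyl)ethenyl]benzene (E/Z mixture)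
Product: 6 1,2-bis(benzyloxy)-4-bromo-5-[2-(3-methoxyphenyl)ethyl]benzene
Conditions: TsNHNH2, NaOAc, DME/H2O, reflux
Reagents that add atoms: none
Why: Diimide reduction; diimide formed thermally from tosylhydrazide delivers H2 to the stilbene C=C in a concerted syn addition and leaves the aryl bromide and benzyl ethers untouched, which catalytic hydrogenation would endanger.

Step 4
Reactants: 6 1,2-bis(benzyloxy)-4-bromo-5-[2-(3-methoxyphenyl)ethyl]benzene
Product: 8 2-{4,5-bis(benzyloxy)-2-[2-(3-methoxyphenyl)ethyl]phenyl}-4,4,5,5-tetramethyl-1,3,2-dioxaborolane, via aryllithium 7 (not isolated)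
Conditions: n-BuLi, THF, −78 °C; then 2-isopropoxy-4,4,5,5-tetramethyl-1,3,2-dioxaborolane, −78 °C to rt; H2O
Reagents that add atoms: 2-isopropoxy-4,4,5,5-tetramethyl-1,3,2-dioxaborolane, CC(C)OB1OC(C)(C)C(C)(C)O1
Why: Bromine–lithium exchange at −78 °C is much faster than any attack on the benzyl ethers, and aryllithium 7 is trapped at boron with loss of isopropoxide to give the pinacol boronate.

Step 5
Reactants: 9 3-bromo-4,5-dihydroxybenzaldehyde
Product: 10 3,4-bis(benzyloxy)-5-bromobenzaldehyde
Conditions: BnBr, K2CO3, DMF, 60 °C
Reagents that add atoms: benzyl bromide, BrCc1ccccc1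
Why: Williamson ether synthesis; both phenols are alkylated with excess benzyl bromide under carbonate conditions, and the non-enolisable aldehyde is unaffected.

Step 6
Reactants: 10 3,4-bis(benzyloxy)-5-bromobenzaldehyde; 8 2-{4,5-bis(benzyloxy)-2-[2-(3-methoxyphenyl)ethyl]phenyl}-4,4,5,5-tetramethyl-1,3,2-dioxaborolane
Product: 11 3,4-bis(benzyloxy)-5-{4,5-bis(benzyloxy)-2-[2-(3-methoxyphenyl)ethyl]phenyl}benzaldehyde
Conditions: Pd(OAc)2 (cat.), 2-dicyclohexylphosphino-2',6'-dimethoxybiphenyl (SPhos, cat.), K3PO4, toluene/H2O, 90 °C
Reagents that add atoms: none
Why: Suzuki–Miyaura cross-coupling; the bromide sits on the formyl-bearing ring, which eases oxidative addition, each partner has only one ortho substituent, and the dialkylbiarylphosphine is suited to such couplings while tolerating the aldehyde and benzyl ethers.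

Step 7
Reactants: 11 3,4-bis(benzyloxy)-5-{4,5-bis(benzyloxy)-2-[2-(3-methoxyphenyl)ethyl]phenyl}benzaldehyde
Product: 13 3,4-bis(benzyloxy)-5-{4,5-bis(benzyloxy)-2-[2-(3-methoxyphenyl)ethyl]phenyl}phenol, via aryl formate 12 (not isolated)
Conditions: mCPBA, CH2Cl2, 0 °C to rt; then K2CO3, MeOH, rt
Reagents that add atoms: 3-chloroperoxybenzoic acid (mCPBA), O=C(OO)c1cccc(Cl)c1
Why: Baeyer–Villiger oxidation of an electron-rich benzaldehyde; the benzyloxy group para to the formyl group makes the aryl group migrate in the Criegee intermediate to give formate 12, which methanolysis cleaves to the phenol, while benzyl ethers, methyl ethers and the bibenzyl chain are inert to the peracid at this temperature.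

Step 8
Reactants: 13 3,4-bis(benzyloxy)-5-{4,5-bis(benzyloxy)-2-[2-(3-methoxyphenyl)ethyl]phenyl}phenol
Product: 14 3,4-bis(benzyloxy)-5-{4,5-bis(benzyloxy)-2-[2-(3-methoxyphenyl)ethyl]phenyl}phenyl trifluoromethanesulfonate
Conditions: Tf2O, pyridine, CH2Cl2, 0 °C
Reagents that add atoms: trifluoromethanesulfonic anhydride, O=S(=O)(OS(=O)(=O)C(F)(F)F)C(F)(F)F
Why: O-Sulfonylation of a phenol with triflic anhydride and pyridine; the hydroxyl has hydrogens at both ortho positions and reacts without hindrance.

Step 9
Reactants: 14 3,4-bis(benzyloxy)-5-{4,5-bis(benzyloxy)-2-[2-(3-methoxyphenyl)ethyl]phenyl}phenyl trifluoromethanesulfonate; 15 4,4,5,5-tetramethyl-2-vinyl-1,3,2-dioxaborolane; 16 3-bromoanisole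
Product: 19 racemic 2-{2-[3,4-bis(benzyloxy)-5-{4,5-bis(benzyloxy)-2-[2-(3-methoxyphenyl)ethyl]phenyl}phenyl]-1-(3-methoxyphenyl)ethyl}-4,4,5,5-tetramethyl-1,3,2-dioxaborolane, via (3-methoxyphenyl)lithium 17 (not isolated), via lithium aryl(vinyl)boronate complex 18 (not isolated)
Conditions: 16, t-BuLi (2 equiv), Et2O, −78 °C; then 15, −78 °C to rt; solvent exchange to THF; then 14, NaOTf, Pd(OAc)2 (cat.), 1,1'-bis(diphenylphosphino)ferrocene (cat.), 60 °C
Reagents that add atoms: none
Why: This is a palladium-catalysed conjunctive cross-coupling of a vinylboron ate complex with an aryl triflate, a known reaction type for aryl migrating groups and aryl triflates. Bromine–lithium exchange on 16 gives 17, which adds to the boron of 15 to form the four-coordinate complex 18. Zerovalent palladium, formed from Pd(OAc)2 and the bisphosphine, inserts into the C–O bond of triflate 14, and the resulting cationic aryl complex of divalent palladium binds the vinyl group of 18. This binding triggers a 1,2-shift of the 3-methoxyphenyl group from boron to the adjacent carbon while palladium bonds the terminal carbon; reductive elimination then forms the CH2–C1(ring B) bond and returns zerovalent palladium. No ring is closed. The one new stereocentre, the boron-bearing benzylic carbon, is formed racemic because the ligand is achiral, and it is removed in step 10, so it needs no control. The selectivity required is the metallate shift over direct transfer of aryl or vinyl from boron to palladium and over β-hydride elimination; the chelating ferrocenyl bisphosphine and the weakly coordinating triflate keep palladium cationic and alkene-bound, NaOTf removes the bromide left by the exchange, and the triflate carbon of 14 has hydrogens at both ortho positions, so oxidative addition and the final bond formation are unhindered.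

Step 10
Reactants: 19 racemic 2-{2-[3,4-bis(benzyloxy)-5-{4,5-bis(benzyloxy)-2-[2-(3-methoxyphenyl)ethyl]phenyl}phenyl]-1-(3-methoxyphenyl)ethyl}-4,4,5,5-tetramethyl-1,3,2-dioxaborolane
Product: 20 1,2-bis(benzyloxy)-3-{4,5-bis(benzyloxy)-2-[2-(3-methoxyphenyl)ethyl]phenyl}-5-[2-(3-methoxyphenyl)ethyl]benzene
Conditions: n-Bu4NF·3H2O, toluene, 90 °C
Reagents that add atoms: none
Why: Fluoride-promoted protodeboronation of a benzylic boronic ester; fluoride forms the borate, whose benzylic C–B bond is cleaved with protonation by water because ring A stabilises the developing carbanion character, and the stereocentre disappears while all ethers are inert.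

Step 11
Reactants: 20 1,2-bis(benzyloxy)-3-{4,5-bis(benzyloxy)-2-[2-(3-methoxyphenyl)ethyl]phenyl}-5-[2-(3-methoxyphenyl)ethyl]benzene
Product: 21 isoplagilin
Conditions: H2 (1 atm), Pd/C, EtOAc/MeOH, rt
Reagents that add atoms: none
Why: Hydrogenolysis of aryl benzyl ethers over palladium on carbon; the methyl ethers, the biaryl and the saturated bridges are untouched, and the bis-catechol should be handled under inert gas because it oxidises in air.

## Compound list

1 | 3,4-bis(benzyloxy)benzaldehyde | O=Cc1ccc(OCc2ccccc2)c(OCc2ccccc2)c1 | starting material
2 | 4,5-bis(benzyloxy)-2-bromobenzaldehyde | O=Cc1cc(OCc2ccccc2)c(OCc2ccccc2)cc1Br | intermediate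
3 | (3-methoxybenzyl)triphenylphosphonium chloride | COc1cccc(C[P+](c2ccccc2)(c2ccccc2)c2ccccc2)c1.[Cl-] | starting material
4 | (3-methoxybenzylidene)triphenylphosphorane (phosphonium ylide) | COc1cccc(C=P(c2ccccc2)(c2ccccc2)c2ccccc2)c1 | intermediate (not isolated)
5 | 1,2-bis(benzyloxy)-4-bromo-5-[2-(3-methoxyphenyl)ethenyl]benzene (E/Z mixture) | COc1cccc(C=Cc2cc(OCc3ccccc3)c(OCc3ccccc3)cc2Br)c1 | intermediate
6 | 1,2-bis(benzyloxy)-4-bromo-5-[2-(3-methoxyphenyl)ethyl]benzene | COc1cccc(CCc2cc(OCc3ccccc3)c(OCc3ccccc3)cc2Br)c1 | intermediate
7 | {4,5-bis(benzyloxy)-2-[2-(3-methoxyphenyl)ethyl]phenyl}lithium | [Li]c1cc(OCc2ccccc2)c(OCc2ccccc2)cc1CCc1cccc(OC)c1 | intermediate (not isolated)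
8 | 2-{4,5-bis(benzyloxy)-2-[2-(3-methoxyphenyl)ethyl]phenyl}-4,4,5,5-tetramethyl-1,3,2-dioxaborolane | COc1cccc(CCc2cc(OCc3ccccc3)c(OCc3ccccc3)cc2B2OC(C)(C)C(C)(C)O2)c1 | intermediate
9 | 3-bromo-4,5-dihydroxybenzaldehyde | O=Cc1cc(O)c(O)c(Br)c1 | starting material
10 | 3,4-bis(benzyloxy)-5-bromobenzaldehyde | O=Cc1cc(Br)c(OCc2ccccc2)c(OCc2ccccc2)c1 | intermediate
11 | 3,4-bis(benzyloxy)-5-{4,5-bis(benzyloxy)-2-[2-(3-methoxyphenyl)ethyl]phenyl}benzaldehyde | COc1cccc(CCc2cc(OCc3ccccc3)c(OCc3ccccc3)cc2-c2cc(C=O)cc(OCc3ccccc3)c2OCc2ccccc2)c1 | intermediate
12 | 3,4-bis(benzyloxy)-5-{4,5-bis(benzyloxy)-2-[2-(3-methoxyphenyl)ethyl]phenyl}phenyl formate | COc1cccc(CCc2cc(OCc3ccccc3)c(OCc3ccccc3)cc2-c2cc(OC=O)cc(OCc3ccccc3)c2OCc2ccccc2)c1 | intermediate (not isolated)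
13 | 3,4-bis(benzyloxy)-5-{4,5-bis(benzyloxy)-2-[2-(3-methoxyphenyl)ethyl]phenyl}phenol | COc1cccc(CCc2cc(OCc3ccccc3)c(OCc3ccccc3)cc2-c2cc(O)cc(OCc3ccccc3)c2OCc2ccccc2)c1 | intermediate
14 | 3,4-bis(benzyloxy)-5-{4,5-bis(benzyloxy)-2-[2-(3-methoxyphenyl)ethyl]phenyl}phenyl trifluoromethanesulfonate | O=S(=O)(Oc1cc(OCc2ccccc2)c(OCc2ccccc2)c(-c2cc(OCc3ccccc3)c(OCc3ccccc3)cc2CCc2cccc(OC)c2)c1)C(F)(F)F | intermediate
15 | 4,4,5,5-tetramethyl-2-vinyl-1,3,2-dioxaborolane | C=CB1OC(C)(C)C(C)(C)O1 | starting material
16 | 3-bromoanisole | COc1cccc(Br)c1 | starting material
17 | (3-methoxyphenyl)lithium | [Li]c1cccc(OC)c1 | intermediate (not isolated)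
18 | lithium (3-methoxyphenyl)(vinyl)pinacolatoborate (ate complex) | [Li+].C=C[B-]1(c2cccc(OC)c2)OC(C)(C)C(C)(C)O1 | intermediate (not isolated)
19 | racemic 2-{2-[3,4-bis(benzyloxy)-5-{4,5-bis(benzyloxy)-2-[2-(3-methoxyphenyl)ethyl]phenyl}phenyl]-1-(3-methoxyphenyl)ethyl}-4,4,5,5-tetramethyl-1,3,2-dioxaborolane | COc1cccc(C(Cc2cc(OCc3ccccc3)c(OCc3ccccc3)c(-c3cc(OCc4ccccc4)c(OCc4ccccc4)cc3CCc3cccc(OC)c3)c2)B2OC(C)(C)C(C)(C)O2)c1 | intermediate
20 | 1,2-bis(benzyloxy)-3-{4,5-bis(benzyloxy)-2-[2-(3-methoxyphenyl)ethyl]phenyl}-5-[2-(3-methoxyphenyl)ethyl]benzene (tetra-O-benzyl isoplagilin) | COc1cccc(CCc2cc(OCc3ccccc3)c(OCc3ccccc3)c(-c3cc(OCc4ccccc4)c(OCc4ccccc4)cc3CCc3cccc(OC)c3)c2)c1 | intermediate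
21 | isoplagilin, 3-{4,5-dihydroxy-2-[2-(3-methoxyphenyl)ethyl]phenyl}-5-[2-(3-methoxyphenyl)ethyl]benzene-1,2-diol | COc1cccc(CCc2cc(O)c(O)c(-c3cc(O)c(O)cc3CCc3cccc(OC)c3)c2)c1 | target

## Step count and risks

Total steps: 11. Longest linear sequence: 10 steps (steps 1–4 and 6–11, from 1 to 21); step 5 is a one-step side branch.

**Step 9 (key step).** The most likely failure is diversion of the palladium intermediate: direct transfer of the 3-methoxyphenyl or vinyl group from boron to palladium (ordinary Suzuki products), β-hydride elimination after the shift, or stalling of the catalyst by bromide carried over from the bromine–lithium exchange. The triflate of 14 is para to an alkoxy group, so oxidative addition is not fast, which gives these pathways time. Fallback: starting from 14, the bridge is installed as a ready-made two-carbon unit. Hydroboration of commercial 3-vinylanisole with 9-borabicyclo[3.3.1]nonane gives 9-[2-(3-methoxyphenyl)ethyl]-9-borabicyclo[3.3.1]nonane F1, which is coupled with 14 in an alkyl–aryl Suzuki–Miyaura reaction using [1,1'-bis(diphenylphosphino)ferrocene]palladium dichloride, PdCl2(dppf), and K3PO4 in THF/H2O. This gives 20 directly and returns to the route at 20, with step 10 no longer needed.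

**Step 10.** Cleavage of the C–B bond may be sluggish, because the boronate is secondary and the 3-methoxy group on ring A stabilises the benzylic carbanion character only weakly; at the temperature then required, oxidation of the borate by traces of air can compete. Fallback: starting from 19, the boronate is oxidised deliberately with NaBO3·4H2O in THF/H2O to the racemic alcohol 2-[3,4-bis(benzyloxy)-5-{4,5-bis(benzyloxy)-2-[2-(3-methoxyphenyl)ethyl]phenyl}phenyl]-1-(3-methoxyphenyl)ethanol F2. Hydrogenolysis of F2 over Pd/C under H2 in acetic acid with a trace of HCl removes the benzylic hydroxyl together with the four benzyl ethers and returns to the route at 21.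

**Step 6.** Protodeboronation of the electron-rich, ortho-alkylated boronate 8 may outrun transmetalation at the hindered biaryl bond, so that the arm-bearing fragment is lost as the reduced arene. Fallback: the polarity is reversed. Starting from 10, Miyaura borylation with bis(pinacolato)diboron, PdCl2(dppf) and KOAc in dioxane gives 3,4-bis(benzyloxy)-5-(4,4,5,5-tetramethyl-1,3,2-dioxaborolan-2-yl)benzaldehyde F3, which is coupled with bromide 6 under the conditions of step 6 and returns to the route at 11. Step 4 is then not needed.

**Step 7.** On the fully assembled biaryl the peracid may oxidise beyond the formyl group, at the electron-rich ring C or at the phenol once some formate has hydrolysed, or hydride migration may compete and give the carboxylic acid. Fallback: the oxidation is moved to the simple bromoaldehyde. Starting from 10, mCPBA gives 3,4-bis(benzyloxy)-5-bromophenyl formate F4, methanolysis gives 3,4-bis(benzyloxy)-5-bromophenol F5, and Suzuki–Miyaura coupling of F5 with 8 under the conditions of step 6, which tolerate a free phenol, returns to the route at 13.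

## Further compounds

F1 | step 9 | 9-[2-(3-methoxyphenyl)ethyl]-9-borabicyclo[3.3.1]nonane | COc1cccc(CCB2C3CCCC2CCC3)c1
F2 | step 10 | racemic 2-[3,4-bis(benzyloxy)-5-{4,5-bis(benzyloxy)-2-[2-(3-methoxyphenyl)ethyl]phenyl}phenyl]-1-(3-methoxyphenyl)ethanol | COc1cccc(C(O)Cc2cc(OCc3ccccc3)c(OCc3ccccc3)c(-c3cc(OCc4ccccc4)c(OCc4ccccc4)cc3CCc3cccc(OC)c3)c2)c1
F3 | step 6 | 3,4-bis(benzyloxy)-5-(4,4,5,5-tetramethyl-1,3,2-dioxaborolan-2-yl)benzaldehyde | O=Cc1cc(B2OC(C)(C)C(C)(C)O2)c(OCc2ccccc2)c(OCc2ccccc2)c1
F4 | step 7 | 3,4-bis(benzyloxy)-5-bromophenyl formate | O=COc1cc(Br)c(OCc2ccccc2)c(OCc2ccccc2)c1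
F5 | step 7 | 3,4-bis(benzyloxy)-5-bromophenol | Oc1cc(Br)c(OCc2ccccc2)c(OCc2ccccc2)c1
A1 | alternative 1 | 8,9-bis(benzyloxy)-4-(methoxymethoxy)-2-[2-(3-methoxyphenyl)ethyl]-6H-benzo[c]chromen-6-one | COCOc1cc(CCc2cccc(OC)c2)cc2c1OC(=O)c1cc(OCc3ccccc3)c(OCc3ccccc3)cc1-2
A2 | alternative 1 | 2-(methoxymethoxy)-4-[2-(3-methoxyphenyl)ethyl]phenyl 4,5-bis(benzyloxy)-2-bromobenzoate | COCOc1cc(CCc2cccc(OC)c2)ccc1OC(=O)c1cc(OCc2ccccc2)c(OCc2ccccc2)cc1Br
A3 | alternative 2 | bis(ortho-quinone) of isoplagilin, 3-{6-[2-(3-methoxyphenyl)ethyl]-3,4-dioxocyclohexa-1,5-dien-1-yl}-5-[2-(3-methoxyphenyl)ethyl]cyclohexa-3,5-diene-1,2-dione | COc1cccc(CCC2=CC(=O)C(=O)C(C3=CC(=O)C(=O)C=C3CCc3cccc(OC)c3)=C2)c1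
A4 | alternative 2 | 2-{5-hydroxy-2-[2-(3-methoxyphenyl)ethyl]phenyl}-4-[2-(3-methoxyphenyl)ethyl]phenol | COc1cccc(CCc2ccc(O)c(-c3cc(O)ccc3CCc3cccc(OC)c3)c2)c1
A5 | alternative 2 | 2-iodoxybenzoic acid | O=C1OI(=O)(O)c2ccccc12
A6 | alternative 3 | racemic cis-5-{2,3-bis(benzyloxy)-5-[2-(3-methoxyphenyl)ethyl]phenyl}-6-[2-(3-methoxyphenyl)ethyl]-3a,4,7,7a-tetrahydro-1,3-benzodioxol-2-one (one enantiomer drawn) | O=C1O[C@H]2CC(CCc3cccc(OC)c3)=C(c3cc(CCc4cccc(OC)c4)cc(OCc4ccccc4)c3OCc3ccccc3)C[C@H]2O1
A7 | alternative 3 | 1,2-bis(benzyloxy)-5-[2-(3-methoxyphenyl)ethyl]-3-[5-(3-methoxyphenyl)-3-methylidenepent-1-en-2-yl]benzene | C=C(CCc1cccc(OC)c1)C(=C)c1cc(CCc2cccc(OC)c2)cc(OCc2ccccc2)c1OCc1ccccc1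
A8 | alternative 3 | vinylene carbonate | O=c1occo1
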